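The G charged in the zeta run over that in the alpha run is 30.2, yet the ratio of their E readings at 30.0 h, in percent of the G charged, is 1.02. That is a difference of 0.2 percentage points against a scatter of 0.3 points per reading. So these closed flasks, in which G turns into E, lie within the scatter on one curve of percent against time, and that curve is what has to be drawn.

| setting | alpha | theta | zeta | green | blue | violet | grey |
|---|---|---|---|---|---|---|---|
| G | 6.3 × 10⁻⁴ M | 0.0039 M | 0.019 M | 8.0 × 10⁻⁴ M | 0.0020 M | 0.0060 M | 0.020 M |
| remark | run made earlier | run made earlier | run made earlier |  |  |  |  |
| time |  |  |  | 30 h | 30 h | 30 h | 30 h |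

- alpha (time / h: E / %): 6.00: 3.3; 12.0: 7.1; 20.0: 10.3; 25.0: 11.7; 30.0: 11.9
- theta (time / h: E / %): 2.50: 1.2; 8.00: 4.7; 15.0: 8.8; 20.0: 10.5; 30.0: 12.0
- zeta (time / h: E / %): 2.50: 0.9; 5.00: 3.2; 8.00: 4.8; 15.0: 8.8; 30.0: 12.1

(scatter of a reading: 0.3 percentage points)

- "hardly changes" means that all values lie within two and a half points (for a concentration: within two and a half percent of the largest)

The curve opens with a foot (an induction period): the theta run reads 1.2 % at 2.50 h. It then steepens, gaining 4.1 points from 8.00 h to 15.0 h, and past a knee near 20.0 h it gains 1.5 points in the next 10.0 h.

To find the level, take E as closing a gap exponentially. The share of the gap open at 15.0 h is then squared at twice that time. So the theta ratio of the later reading to the earlier, 1.36, less one, is the share still open at 15.0 h, 0.364. Dividing the 15.0 h reading by one less that share gives 13.8 %, a reading with the scatter of its parts. This is the closing level P, the percent of the G charged that E runs into.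

The same share gives a closing time of 14.8 h. Put on the alpha run, P and this time give 10.2 % at 20.0 h, where alpha read 10.3 %. At 2.50 h they give 2.14 %, where theta read 1.2 %, and at 8.00 h they give 5.76 %, where theta read 4.7 %, so the exponential runs above these early readings and is of use for the late part of the curve.

* amount of E at the end, in percent of the G charged for green, blue, violet, grey, in this order
* how that number moves from the first to the last of them (rises, then falls / rises all the way / hardly changes / falls, then rises / falls all the way)

The reckoning here takes the mean of the 30.0 h readings, 12.0 %, for each new flask, since grey's 0.020 M lies just above zeta's 0.019 M and the other charges lie inside the tested range. The forecast gives the same: 12 %, 12 %, 12 % and 12 %, a row that hardly changes, holding that “fractional conversion does not depend on concentration”.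

    G → X (k = 0.0471 h⁻¹)
    X → E (k = 0.0905 h⁻¹)
    G → L (k = 0.305 h⁻¹)
    D → Z (k = 0.0706 h⁻¹)
    Q → D (k = 0.0909 h⁻¹)
    L → Q (k = 0.0415 h⁻¹)

Green, blue, violet and grey give 12.2 %, 12.2 %, 12.2 % and 12.2 %, so the row hardly changes. Green at 30.0 h stands 1.6 points under P, 13.8 %, and holds 1.19 % of X, which turns into E. Grey's E of 8.77 % at 15.0 h and 12.2 % at 30.0 h go through the same rule to a level of 14.4 %, and grey holds 13.4 % of E at 300 h.

(The earlier runs and the new flask were computed on assumed constants; the scatter is artificial.)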